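The 5-oxo-2,5-dihydrofuran ring (O1, C2, C3, C4, C5) is cut at O1–C2 and C3=C4. This gives a C2–C3 bis-electrophile and a glycolate O1–C5–C4 bis-nucleophile. The feature exploited is that quaternary C2 lies between the ester carbonyl and C3. With C3 as an aryl ketone, C2 is the α-carbon of a β-keto ester, where a tertiary chloride still undergoes SN2 with inversion. The precursor is an acyclic, enantioenriched (2S)-α-benzyl-α-chloro aroylacetate. In one flask, cesium benzyloxyacetate displaces chloride (O1–C2, stereocentre fixed). DBU then condenses the glycolate CH2 with the ketone (C3=C4) and closes the ring. The dihydrobenzofuran centre comes from Shi epoxidation and 5-exo opening.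

Key step: step 7

Assumption: the sense of induction of the copper–ligand chlorination catalyst on acyclic keto ester 9 is fixed by the ligand antipode. Both antipodes are accessible, and the one that delivers the (2S)-chloride is meant.

Step 1
Reactants: 1 methyl 3-(4-hydroxyphenyl)propanoate; 2 prenyl bromide (1-bromo-3-methylbut-2-ene)
Product: 3 methyl 3-[4-hydroxy-3-(3-methylbut-2-en-1-yl)phenyl]propanoate
Conditions: NaH, toluene, 0 °C to rt
Reagents that add atoms: none
Why: ortho-C-alkylation of a sodium phenoxide; in a non-polar solvent the tight ion pair shields oxygen and steers the allylic bromide to the ortho carbon, the para position being blocked by the side chain.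

Step 2
Reactants: 3 methyl 3-[4-hydroxy-3-(3-methylbut-2-en-1-yl)phenyl]propanoate
Product: 4 methyl 3-[4-(tert-butyldimethylsilyloxy)-3-(3-methylbut-2-en-1-yl)phenyl]propanoate
Conditions: TBSCl, imidazole, DMF, rt
Reagents that add atoms: tert-butyldimethylsilyl chloride, CC(C)(C)[Si](C)(C)Cl
Why: standard silyl ether formation, needed because a free para-alkylphenol would be oxidised by peroxymonosulfate in the next step.

Step 3
Reactants: 4 methyl 3-[4-(tert-butyldimethylsilyloxy)-3-(3-methylbut-2-en-1-yl)phenyl]propanoate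
Product: 5 methyl 3-[4-(tert-butyldimethylsilyloxy)-3-{[(2R)-3,3-dimethyloxiran-2-yl]methyl}phenyl]propanoate
Conditions: D-fructose-derived Shi ketone (1,2:4,5-di-O-isopropylidene-β-D-erythro-2,3-hexodiulo-2,6-pyranose, 30 mol %), Oxone, K2CO3, Bu4NHSO4 (cat.), MeCN–CH2(OMe)2, aq. Na2B4O7–Na2EDTA buffer, 0 °C
Reagents that add atoms: Oxone (active component potassium peroxymonosulfate), [K+].[O-]S(=O)(=O)OO
Why: Shi asymmetric epoxidation; the chiral dioxirane meets the trisubstituted alkene in a spiro transition state on the face that should give the (R)-epoxide, as it does for trans-disubstituted and trisubstituted alkenes with this ketone antipode.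

Step 4
Reactants: 5 methyl 3-[4-(tert-butyldimethylsilyloxy)-3-{[(2R)-3,3-dimethyloxiran-2-yl]methyl}phenyl]propanoate
Product: 7 methyl 3-[(2S)-2-(2-hydroxypropan-2-yl)-2,3-dihydro-1-benzofuran-5-yl]propanoate, via epoxy phenoxide 6 (not isolated)
Conditions: TBAF, THF, 0 °C to rt; then H2O
Reagents that add atoms: none
Why: fluoride desilylation frees the phenoxide, which opens the epoxide at its less hindered secondary carbon in a 5-exo-tet SN2 with inversion, so the (R)-epoxide carbon becomes the (2S)-dihydrobenzofuran centre.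

Step 5
Reactants: 7 methyl 3-[(2S)-2-(2-hydroxypropan-2-yl)-2,3-dihydro-1-benzofuran-5-yl]propanoate; 8 4-(benzyloxy)benzoyl chloride
Product: 9 methyl 3-[4-(benzyloxy)phenyl]-2-{[(2S)-2-(2-hydroxypropan-2-yl)-2,3-dihydro-1-benzofuran-5-yl]methyl}-3-oxopropanoate (both C2 epimers)
Conditions: LiHMDS (3.2 equiv), THF, −78 °C; 8, −78 °C; then H2O
Reagents that add atoms: none
Why: crossed Claisen-type C-acylation of a lithium ester enolate with a non-enolisable aroyl chloride; the extra base stores the product as its enolate, the hindered tertiary lithium alkoxide should acylate far more slowly at −78 °C, and the uncontrolled C2 centre is planarised in the next step.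

Step 6
Reactants: 9 methyl 3-[4-(benzyloxy)phenyl]-2-{[(2S)-2-(2-hydroxypropan-2-yl)-2,3-dihydro-1-benzofuran-5-yl]methyl}-3-oxopropanoate
Product: 10 methyl (2S)-3-[4-(benzyloxy)phenyl]-2-chloro-2-{[(2S)-2-(2-hydroxypropan-2-yl)-2,3-dihydro-1-benzofuran-5-yl]methyl}-3-oxopropanoate
Conditions: NCS, Cu(OTf)2 (10 mol %), spiro pyridine–oxazoline ligand (SPYMOX type, 12 mol %), 4 Å MS, toluene, 0 °C
Reagents that add atoms: N-chlorosuccinimide, O=C1CCC(=O)N1Cl
Why: catalytic enantioselective electrophilic α-chlorination of a β-keto ester; both carbonyl oxygens chelate the chiral divalent-copper complex, the ligand blocks one face of the planar enolate and NCS delivers chlorine to the other, which sets C2 as (S), and any residual C2 epimer is a diastereomer that chromatography can remove.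

Step 7
Reactants: 10 methyl (2S)-3-[4-(benzyloxy)phenyl]-2-chloro-2-{[(2S)-2-(2-hydroxypropan-2-yl)-2,3-dihydro-1-benzofuran-5-yl]methyl}-3-oxopropanoate; 11 (benzyloxy)acetic acid
Product: 14 methyl (2R)-4-(benzyloxy)-3-[4-(benzyloxy)phenyl]-2-{[(2S)-2-(2-hydroxypropan-2-yl)-2,3-dihydro-1-benzofuran-5-yl]methyl}-5-oxo-2,5-dihydrofuran-2-carboxylate, via acyloxy keto ester 12 (not isolated), via aldol lactone 13 (not isolated)
Conditions: 11, Cs2CO3 (0.5 equiv per 11), 4 Å MS, DMF, rt; 10, rt to 40 °C; then DBU, same flask, 40 °C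
Reagents that add atoms: none
Why: The carboxylate oxygen of cesium benzyloxyacetate attacks C2 of 10 opposite to chloride; overlap with the two flanking carbonyl π* orbitals lowers this SN2 transition state at the tertiary carbon while the same groups suppress ionisation, so (2S)-10 should give (2R)-12 with inversion, the C–Cl configuration of the substrate being the only control element for the new O1–C2 stereocentre. DBU then enolises the OCH2 group of 12, its carbon adds to the aryl ketone to give aldol lactone 13, and E1cB loss of water installs C3=C4 and erases the transient centres at C3 and C4. The closest known reaction types are the stereospecific displacement of enantioenriched tertiary α-chloro-β-keto esters by azide, thiolate, fluoride and phenoxide, and the base-mediated condensation of α-(alkoxyacetoxy) aryl ketones to alkoxy-aryl butenolides with a quaternary γ-carbon. The single ring closes in a 5-(enolendo)-exo-trig aldol mode, formally unfavourable but routine for α-acyloxy ketones because the ester oxygen in the tether relaxes the geometry. The step needs substitution over E2 loss of HCl toward the benzylidene keto ester, which the weakly basic, carbonate-free cesium carboxylate secures, and attack at the ketone instead of the methyl ester, which the higher electrophilicity of the ketone and the irreversible dehydration to the aryl-conjugated butenolide secure. Holding DBU back until 10 is consumed keeps the glycolate carbanion away from the C–Cl bond.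

Step 8
Reactants: 14 methyl (2R)-4-(benzyloxy)-3-[4-(benzyloxy)phenyl]-2-{[(2S)-2-(2-hydroxypropan-2-yl)-2,3-dihydro-1-benzofuran-5-yl]methyl}-5-oxo-2,5-dihydrofuran-2-carboxylate
Product: 15 methyl (2R)-4-hydroxy-3-(4-hydroxyphenyl)-2-{[(2S)-2-(2-hydroxypropan-2-yl)-2,3-dihydro-1-benzofuran-5-yl]methyl}-5-oxo-2,5-dihydrofuran-2-carboxylate (target)
Conditions: H2 (1 atm), Pd/C, EtOAc–MeOH, rt
Reagents that add atoms: none
Why: catalytic hydrogenolysis cleaves the aryl benzyl ether and the enol benzyl ether together, while the tetrasubstituted C3=C4 bond, the esters and both stereocentres should stay untouched.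

Compound list
1 | methyl 3-(4-hydroxyphenyl)propanoate | COC(=O)CCc1ccc(O)cc1 | starting material
2 | prenyl bromide (1-bromo-3-methylbut-2-ene) | CC(C)=CCBr | starting material
3 | methyl 3-[4-hydroxy-3-(3-methylbut-2-en-1-yl)phenyl]propanoate | COC(=O)CCc1ccc(O)c(CC=C(C)C)c1 | intermediate
4 | methyl 3-[4-(tert-butyldimethylsilyloxy)-3-(3-methylbut-2-en-1-yl)phenyl]propanoate | COC(=O)CCc1ccc(O[Si](C)(C)C(C)(C)C)c(CC=C(C)C)c1 | intermediate
5 | methyl 3-[4-(tert-butyldimethylsilyloxy)-3-{[(2R)-3,3-dimethyloxiran-2-yl]methyl}phenyl]propanoate | COC(=O)CCc1ccc(O[Si](C)(C)C(C)(C)C)c(C[C@H]2OC2(C)C)c1 | intermediate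
6 | methyl 3-[3-{[(2R)-3,3-dimethyloxiran-2-yl]methyl}-4-hydroxyphenyl]propanoate (present as its phenoxide, not isolated) | COC(=O)CCc1ccc(O)c(C[C@H]2OC2(C)C)c1 | intermediate
7 | methyl 3-[(2S)-2-(2-hydroxypropan-2-yl)-2,3-dihydro-1-benzofuran-5-yl]propanoate | COC(=O)CCc1ccc2c(c1)C[C@@H](C(C)(C)O)O2 | intermediate
8 | 4-(benzyloxy)benzoyl chloride | O=C(Cl)c1ccc(OCc2ccccc2)cc1 | starting material
9 | methyl 3-[4-(benzyloxy)phenyl]-2-{[(2S)-2-(2-hydroxypropan-2-yl)-2,3-dihydro-1-benzofuran-5-yl]methyl}-3-oxopropanoate (C2 epimers) | COC(=O)C(Cc1ccc2c(c1)C[C@@H](C(C)(C)O)O2)C(=O)c1ccc(OCc2ccccc2)cc1 | intermediate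
10 | methyl (2S)-3-[4-(benzyloxy)phenyl]-2-chloro-2-{[(2S)-2-(2-hydroxypropan-2-yl)-2,3-dihydro-1-benzofuran-5-yl]methyl}-3-oxopropanoate | COC(=O)[C@](Cl)(Cc1ccc2c(c1)C[C@@H](C(C)(C)O)O2)C(=O)c1ccc(OCc2ccccc2)cc1 | intermediate
11 | (benzyloxy)acetic acid | OC(=O)COCc1ccccc1 | starting material
12 | methyl (2R)-2-[(benzyloxyacetyl)oxy]-3-[4-(benzyloxy)phenyl]-2-{[(2S)-2-(2-hydroxypropan-2-yl)-2,3-dihydro-1-benzofuran-5-yl]methyl}-3-oxopropanoate (not isolated) | COC(=O)[C@](Cc1ccc2c(c1)C[C@@H](C(C)(C)O)O2)(OC(=O)COCc1ccccc1)C(=O)c1ccc(OCc2ccccc2)cc1 | intermediate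
13 | methyl (2R)-4-(benzyloxy)-3-[4-(benzyloxy)phenyl]-3-hydroxy-2-{[(2S)-2-(2-hydroxypropan-2-yl)-2,3-dihydro-1-benzofuran-5-yl]methyl}-5-oxooxolane-2-carboxylate (C3 and C4 undefined, not isolated) | COC(=O)[C@]1(Cc2ccc3c(c2)C[C@@H](C(C)(C)O)O3)OC(=O)C(OCc2ccccc2)C1(O)c1ccc(OCc2ccccc2)cc1 | intermediate
14 | methyl (2R)-4-(benzyloxy)-3-[4-(benzyloxy)phenyl]-2-{[(2S)-2-(2-hydroxypropan-2-yl)-2,3-dihydro-1-benzofuran-5-yl]methyl}-5-oxo-2,5-dihydrofuran-2-carboxylate | COC(=O)[C@]1(Cc2ccc3c(c2)C[C@@H](C(C)(C)O)O3)OC(=O)C(OCc2ccccc2)=C1c1ccc(OCc2ccccc2)cc1 | intermediate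
15 | methyl (2R)-4-hydroxy-3-(4-hydroxyphenyl)-2-{[(2S)-2-(2-hydroxypropan-2-yl)-2,3-dihydro-1-benzofuran-5-yl]methyl}-5-oxo-2,5-dihydrofuran-2-carboxylate | COC(=O)[C@]1(Cc2ccc3c(c2)C[C@@H](C(C)(C)O)O3)OC(=O)C(O)=C1c1ccc(O)cc1 | target

Total step count: 8. Longest linear sequence: 8 steps (1 to 15).

Steps most likely to fail

Step 7. Three things may go wrong:
- Dehydrochlorination may overtake the displacement.
- The configuration at C2 may erode through degenerate chloride exchange.
- The glycolate carbanion may close onto the ester carbonyl instead of the ketone.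

The fallback sets out from 9 and returns at 14. It makes O1–C2 by oxidative umpolung instead of substitution. PhI(OAc)2 is warmed with 11 under reduced pressure to exchange its ligands and give bis(benzyloxyacetoxy)iodobenzene F1. F1 acyloxylates the enol of 9 at C2, which is the known α-acyloxylation of α-substituted β-keto esters with trivalent-iodine dicarboxylates. This should give isolated 12 together with the (2S)-epimeric acyloxy keto ester F2. Separate treatment with DBU in MeCN closes the ring to 14 and the (2S)-epimeric lactone F3. These two are diastereomers because of the dihydrobenzofuran centre, so preparative HPLC can part them.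

Step 6. Facial discrimination on an acyclic methyl ester may be poor. Turnover may also slow through binding of the tertiary alcohol to copper.

The fallback sets out from 9 and returns at 10. It replaces asymmetric catalysis by resolution. Unselective chlorination (NCS, Mg(ClO4)2 cat., MeCN) gives 10 together with the (2R)-epimeric chloride F4. As diastereomers, the two are separated by preparative HPLC or fractional crystallisation. F4 is returned to 9 with Zn dust in AcOH and recycled.

Step 1. O-alkylation, a second prenylation at the other ortho position, and acid-induced closure of the product to a chroman may all drain material.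

The fallback sets out from 1 and returns at 3. It fixes the regiochemistry with a halogen. Mono-iodination ortho to the hydroxyl group (NIS, TsOH cat., MeCN) gives methyl 3-(4-hydroxy-3-iodophenyl)propanoate F5. Stille coupling of F5 with tributyl(3-methylbut-2-en-1-yl)stannane (Pd(PPh3)4, DMF, 80 °C) then gives 3.

Further compounds
F1 | step 7 | bis(benzyloxyacetoxy)iodobenzene | O=C(COCc1ccccc1)OI(OC(=O)COCc1ccccc1)c1ccccc1
F2 | step 7 | methyl (2S)-2-[(benzyloxyacetyl)oxy]-3-[4-(benzyloxy)phenyl]-2-{[(2S)-2-(2-hydroxypropan-2-yl)-2,3-dihydro-1-benzofuran-5-yl]methyl}-3-oxopropanoate | COC(=O)[C@@](Cc1ccc2c(c1)C[C@@H](C(C)(C)O)O2)(OC(=O)COCc1ccccc1)C(=O)c1ccc(OCc2ccccc2)cc1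
F3 | step 7 | methyl (2S)-4-(benzyloxy)-3-[4-(benzyloxy)phenyl]-2-{[(2S)-2-(2-hydroxypropan-2-yl)-2,3-dihydro-1-benzofuran-5-yl]methyl}-5-oxo-2,5-dihydrofuran-2-carboxylate | COC(=O)[C@@]1(Cc2ccc3c(c2)C[C@@H](C(C)(C)O)O3)OC(=O)C(OCc2ccccc2)=C1c1ccc(OCc2ccccc2)cc1
F4 | step 6 | methyl (2R)-3-[4-(benzyloxy)phenyl]-2-chloro-2-{[(2S)-2-(2-hydroxypropan-2-yl)-2,3-dihydro-1-benzofuran-5-yl]methyl}-3-oxopropanoate | COC(=O)[C@@](Cl)(Cc1ccc2c(c1)C[C@@H](C(C)(C)O)O2)C(=O)c1ccc(OCc2ccccc2)cc1
F5 | step 1 | methyl 3-(4-hydroxy-3-iodophenyl)propanoate | COC(=O)CCc1ccc(O)c(I)c1
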